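Saturday's run left 46% ring at 30.0 h, and I took the remainder for chains.

| flask | starting material | remark | time |
|---|---|---|---|
| Thursday's | 2.1 M | run made earlier |  |
| Saturday's | 1.1 M | run made earlier |  |
| Sunday's | 1.6 M | run made earlier |  |
| north | 2.1 M | a closed flask charged with all of it at once and left for 3.0 d | 3.0 d |
| north-west | 2.1 M | one stirred flow tank at steady state, fed with the mixture as stated, mean residence time 3.0 d |  |

Thursday's run (percent of the starting material charged)

| time / d | ring / % | open dimer / % |
|---|---|---|
| 0.250 | 23 | 41 |
| 0.500 | 30 | 41 |
| 1.25 | 31 | 40 |
| 3.00 | 32 | 35 |

Saturday's run (percent of the starting material charged)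

| time / h | ring / % | open dimer / % |
|---|---|---|
| 5.00 | 27 | 37 |
| 15.0 | 41 | 33 |
| 30.0 | 46 | 37 |
| 40.0 | 42 | 36 |

Sunday's run (percent of the starting material charged)

| time / h | ring / % | open dimer / % |
|---|---|---|
| 10.0 | 30 | 35 |
| 20.0 | 36 | 37 |
| 30.0 | 33 | 39 |
| 40.0 | 33 | 32 |

(each reading ± 2 percentage points)

- the set-up with the highest share of ring in all that became ring or open dimer or open trimer, at the outlet or at the end ("none" if the first two lie within 2 percentage points) (north / north-west / none)
- share of ring in all that became ring or open dimer or open trimer, at the outlet or at the end, north
- share of ring in all that became ring or open dimer or open trimer, at the outlet or at the end, north-west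

- percent here means starting material units held: one open dimer counts as two
- percent here means starting material units held: one open trimer counts as three
- the stated concentrations are those of everything mixed, before any reaction; amounts are the same in each set-up
- the analysis behind the earlier runs scatters by 2 percentage points, standard deviation
- the earlier runs were made in a closed, stirred flask
- a reading or a percentage of ring counts all its forms, free or not
- the share counts what is present at the end, not what went on to other products

I read ring closure as first order in starting material and chain growth as second order. Equal use is then the zero of my scale. With r the charge over the level of equal use, a closed flask ends at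

ring share (the selectivity) = ln(1 + r) / r

Setting r = 3 gives 46.2%, Saturday's reading, so the level stood at 0.367 M. This even level, the concentration of starting material at which closure and chain growth consume it equally, carried my reckoning. Saturday's 27% ring at 5.00 h then put starting material at 0.779 even levels, which gave a closure constant k of 2.58 d⁻¹.

I drew north with r = 5.73. Chains started ahead of ring by that factor. The crossing came at 0.206 d with ring at 21.2%, sooner than north's 3.0 d. The level was 33.3%.

For north-west, with f the unused part of the charge:

1 − f = k t f (1 + r f), so f = 8.10%

The outlet held 0.170 M, and the share was 68.3%.

The forecast gave north-west, with 32% for north and 65% for north-west, “favouring first-order closure”.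

The flasks gave north-west: north 29.5%, north-west 68.8%.

    starting material → ring (k = 3.80 × 10⁻⁵ s⁻¹)
    2 starting material → open dimer (k = 4.95 × 10⁻⁵ M⁻¹ s⁻¹)
    starting material + open dimer → open trimer (k = 4.02 × 10⁻⁵ M⁻¹ s⁻¹)
    starting material + ring ⇌ idle adduct, settled at all times (K = 0.195 M⁻¹)
    ring → over-reaction product (k = 2.73 × 10⁻⁹ s⁻¹)

From the even level of 0.367 M, the closed-flask line had given 33.3% for north, which ended at 29.5%, and the tank balance had given 68.3% for north-west, which ended at 68.8%. The neighbour of north charged 0.53 M has r = 1.44, and the same line gives 61.9%. That flask ended with a share of 60.6%.

(The numbers in the tables are calculated with made-up constants, and the scatter is random.)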